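## The problem

Compound 17, octadecyl 3-(2,4-dihydroxy-3-methoxyphenyl)propanoate, has one ring, a benzene with four contiguous substituents, and no stereocentre, so nothing has to be controlled in space and everything in position. The chain is simple: the benzylic carbon C7, C8 and the ester carbon C9 hang from C1, and C9 carries the primary C18 alkoxy group of octadecan-1-ol 13. The difficulty lies in the ring, where C1 (carbon), C2 (OH), C3 (OMe) and C4 (OH) follow one another, so that the methoxy group is flanked by two free phenols and the chain sits ortho to one of them. Two features are fragile: the 2-methoxyresorcinol nucleus is oxidised easily once both phenols are free, especially as a phenoxide in air, and the C2 hydroxyl can attack C9 under acid, base or heat, closing a six-membered lactone (a dihydrocoumarin) and expelling 13. The free phenols should therefore appear late, and the last operations must be mild and close to neutral. The enabling feature is that C1 and C2 are neighbours lying beside the C3 methoxy group, the pattern produced when a 3-methoxybenzyne spanning C1–C2 takes a carbon nucleophile at the carbon remote from the methoxy group and an electrophile at the carbon next to it. The C3 methoxy group and the C4 oxygen can then come from an inexpensive guaiacol, and only the chain and the C2 oxygen have to be introduced.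

## Retrosynthesis

**17 ⇒ 16.** The O–Si bond at the C4 oxygen is cut. The silyl group that carries this phenol through the organometallic chemistry is kept to the end, so the oxidation-prone diphenol exists only as the final product. The forward reaction is a fluoride cleavage that must leave the ortho-hydroxy ester intact, which calls for buffered conditions.

**16 ⇒ 12 + 13.** The acyl–oxygen bond at C9 is cut, and in the forward sense the C2 oxygen is the leaving group. Lactone 12 is an internal aryl ester, so it is already an activated acyl donor and no coupling reagent is needed. The neighbouring option, esterifying the corresponding free hydroxy acid with 13, would have to compete with this same lactonisation. The cut removes more than half the mass of the molecule and leaves a small bicyclic lactone. The forward step asks for opening by the alkoxide 14, with the less basic phenoxide 15 as the thermodynamic sink.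

**12 ⇒ 11 ⇒ 9 (through 10).** No skeletal bond is cut here; the oxidation level of C9 and the heteroatom at C2 are adjusted. Lactone 12 comes from lactol 11 by oxidation. Lactol 11 comes from phenol acetal 10 by acid hydrolysis with capture of C9 by the C2 hydroxyl. Phenol 10 comes from boronate 9 by oxidation of the C2–B bond. C9 is carried at the aldehyde level as a cyclic acetal because an acetal is inert to a lithium amide and a Grignard reagent, whereas an ester is not. Boron is the placeholder for oxygen because arylmagnesium species are borylated far more cleanly than they are oxygenated.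

**9 ⇒ 2 + 4 + 5.** The C1–C7 bond and the C2–B bond are cut together, which corresponds to aryne 7 across C1–C2. This double cut is preferred over two separate ones (cross-coupling at the C–Cl bond followed by a second, less certain metalation next to the new chain) because a single deprotonation, at the hydrogen between chlorine and methoxy, fixes the position of both new substituents. The precursors are the trisubstituted arene 2, the three-carbon Grignard reagent 4 and the commercial borate 5, in place of a tetrasubstituted arene. The forward reaction requires site-selective lithiation to 6, β-elimination of 6 to give 7, regioselective carbomagnesiation to 8 and borylation.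

**2 ⇒ 1 and 4 ⇒ 3.** An O–Si bond and a C–Mg bond are cut, leading to 4-chloro-2-methoxyphenol 1 and 2-(2-bromoethyl)-1,3-dioxolane 3, both purchasable. The silyl group must be bulky enough not to direct lithiation to its own ortho position and not to migrate to carbon.

## Roads not taken

**Alternative 1:** The carbocycle itself is cut, at the C3–C4 bond. In the forward key step the methoxymethyl ketone enolate of dioctadecyl 4-(2-methoxyacetyl)heptanedioate A1 attacks one of its two equivalent ester arms (an intramolecular Claisen condensation). The product is octadecyl 3-(3-methoxy-2,4-dioxocyclohexyl)propanoate A2, which must then lose one molecule of hydrogen to become the arene.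
- Merits: A1 is symmetric, so either arm gives the same A2; the substitution pattern follows from connectivity alone; and the octadecyl ester is present from the outset, so it never has to be made next to a free phenol.
- Weak points: Dieckmann closure between the two ester arms of A1 also forms a six-membered ring and competes, so the outcome depends on equilibration under an alkoxide matched to the ester. One of the two C18 chains is expelled as 13. A2 needs a separate dehydrogenation of an oxidation-sensitive α-methoxy diketone, under conditions where the new ortho-hydroxy ester can lactonise. Assembling A1 requires double conjugate addition at the less acidic α-carbon of a methoxymethyl ketone, against its natural enolisation preference.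
- Comparison: building the ring de novo is more general with respect to substitution. For a pattern that a commodity arene already carries in large part it is longer and less certain than installing the two missing substituents in one operation, as the chosen plan does.

**Alternative 2:** The C8–C9 and C9–O bonds are cut in a three-component sense. In the forward key step 1,3-bis(benzyloxy)-4-ethenyl-2-methoxybenzene A3, carbon monoxide and 13 combine under catalysis by a palladium hydride generated from Pd(OAc)2, a bidentate phosphine and a sulfonic acid. The product is octadecyl 3-[2,4-bis(benzyloxy)-3-methoxyphenyl]propanoate A4. Hydrogenolysis of A4 then releases 17.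
- Merits: the step is convergent and atom-economic and attaches the C18 alcohol directly. The C2 oxygen of A4 stays benzylated until the end, so no lactone can form. The final hydrogenolysis of A4 is neutral and is cleaner than the fluoride step of the chosen route.
- Weak points: styrenes tend to deliver the alkoxycarbonyl group to the benzylic carbon, so the linear ester A4 requires bidentate phosphines and careful tuning, here with an ortho-benzyloxy group beside the alkene of A3. A stoichiometric, solid C18 alcohol is a poorer partner than a solvent alcohol in the alcoholysis of the acylpalladium intermediate. Pressurised carbon monoxide is needed. A3 is not an article of commerce and has to be made in several steps from an arene that already carries the complete oxygenation pattern, so the regiochemical problem of the ring is moved upstream rather than solved.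
- Comparison: with A3 in hand this road would be shorter than the chosen one and would end more gently, since A4 is one neutral step from 17. The chosen plan offers instead a cheap starting phenol, no gas handling, and ring regiochemistry decided by one mechanistic event.

**Alternative 3:** The C7–C8 bond is cut, and a bond from the C2 oxygen to C9 is formed transiently. The Mannich base 4-[(dimethylamino)methyl]-2-methoxybenzene-1,3-diol A5 releases the ortho-quinone methide 3-hydroxy-2-methoxy-6-methylidenecyclohexa-2,4-dien-1-one A6. A6 is trapped in a [4+2] sense by the ketene silyl acetal trimethyl{[1-(octadecyloxy)ethenyl]oxy}silane A7. The product is the chroman ortho ester 8-methoxy-2-(octadecyloxy)-2-[(trimethylsilyl)oxy]-3,4-dihydro-2H-chromen-7-ol A8, which should collapse to 17 on mild hydrolysis.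
- Merits: this is the shortest road on paper. The ester oxidation level and the octadecyl group arrive together, and the symmetry of the parent diphenol makes the ring regiochemistry trivial.
- Weak points: A5 has a free C4 hydroxyl para to the aminomethyl carbon, so elimination in the para mode competes with formation of A6. The free phenols protonate the acid-labile A7, which is a high-boiling reagent that cannot be purified by distillation and must be used in excess. Double aminomethylation threatens the preparation of A5. The collapse of A8 can expel either the aryloxy group (giving 17) or 13 (giving a lactone), and nothing in the structure decides between them.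
- Comparison: in step count this road is clearly better than the chosen one. The chosen plan is longer, but its steps are standard transformations with predictable selectivity, and the ester-versus-lactone question is settled thermodynamically (phenoxide formation in step 6) rather than by kinetic partitioning of an ortho ester.

Key step: step 3

Remark: the target has no stereocentre; the only stereocentre of the route, the hemiacetal carbon of 11, is formed as a racemate and removed in step 5.

## Route

Step 1
Reactants: 1 4-chloro-2-methoxyphenol
Product: 2 (4-chloro-2-methoxyphenoxy)tri(propan-2-yl)silane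
Conditions: i-Pr3SiCl (1.2 equiv), imidazole (2.5 equiv), DMF, rt
Reagents that add atoms: chlorotri(propan-2-yl)silane, CC(C)[Si](Cl)(C(C)C)C(C)C
Why: Imidazole-mediated silylation of a phenol; the bulky triisopropylsilyl ether tolerates lithium amides and Grignard reagents, is a poor director of ortho-lithiation and is slow to undergo anionic silyl migration.

Step 2
Reactants: 3 2-(2-bromoethyl)-1,3-dioxolane
Product: 4 [2-(1,3-dioxolan-2-yl)ethyl]magnesium bromide
Conditions: Mg turnings (1.5 equiv), cat. 1,2-dibromoethane, THF, 25–30 °C; solution titrated and used directly
Reagents that add atoms: magnesium, [Mg]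
Why: Grignard formation by insertion of magnesium into a primary alkyl bromide; the acetal masks the future ester carbon, and keeping the temperature at or below 30 °C avoids the known thermal fragmentation of this acetal-bearing reagent.

Step 3
Reactants: 2 (4-chloro-2-methoxyphenoxy)tri(propan-2-yl)silane, 4 [2-(1,3-dioxolan-2-yl)ethyl]magnesium bromide, 5 2-isopropoxy-4,4,5,5-tetramethyl-1,3,2-dioxaborolane
Product: 9 {4-[2-(1,3-dioxolan-2-yl)ethyl]-2-methoxy-3-(4,4,5,5-tetramethyl-1,3,2-dioxaborolan-2-yl)phenoxy}tri(propan-2-yl)silane, via aryllithium 6 (not isolated), via aryne 7 (not isolated), via arylmagnesium bromide 8 (not isolated)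
Conditions: lithium 2,2,6,6-tetramethylpiperidide (from 2,2,6,6-tetramethylpiperidine and n-BuLi, 1.15 equiv), THF, −78 °C, 1 h; transfer by cannula into 4 (2.5 equiv) in THF at 0 °C, then rt, 2 h; 5 (4 equiv), −78 °C → rt; aq. NH4Cl
Reagents that add atoms: none
Why: The hindered lithium amide removes the hydrogen flanked by chlorine and methoxy, the most acidic one because both neighbours withdraw inductively and the methoxy oxygen coordinates lithium, giving aryllithium 6, which is stable at −78 °C. When 6 is run into the excess Grignard reagent at 0 °C, the chloride is expelled as its lithium salt and aryne 7 forms across C1–C2 in the presence of its trap. The alkylmagnesium adds at C1, the aryne carbon remote from the methoxy group, because the inductively withdrawing C3–O bond distorts the aryne so that C1 is the more electrophilic terminus and the carbanion developing at C2 is stabilised by the adjacent oxygen, which can also chelate magnesium. The resulting 2,6-disubstituted arylmagnesium 8 is captured by borate 5 with loss of isopropoxide, forming the C2–B bond. The closest known reaction type is the carbomagnesiation of 3-alkoxybenzynes generated from ortho-metalated haloarenes with electrophilic quench of the 2-alkoxyarylmagnesium, combined with the standard borylation of aryl Grignard reagents by pinacol isopropyl borate. No ring closes and no stereocentre is formed. The step needs site selectivity in the deprotonation and regioselectivity in the addition, both secured by the C3 methoxy group, and capture of 7 by 4 in preference to 6, 8 or the amide, which inverse addition into an excess of the unhindered alkyl reagent and the bulk of the amide secure. The acetal and the silyl ether are inert to all species present, and surplus 4 is consumed by the excess of 5.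

Step 4
Reactants: 9 {4-[2-(1,3-dioxolan-2-yl)ethyl]-2-methoxy-3-(4,4,5,5-tetramethyl-1,3,2-dioxaborolan-2-yl)phenoxy}tri(propan-2-yl)silane
Product: 11 8-methoxy-7-{[tri(propan-2-yl)silyl]oxy}-3,4-dihydro-2H-chromen-2-ol (racemic hemiacetal), via phenol acetal 10 (not isolated)
Conditions: 30% aq. H2O2, 1 M NaOH, THF, 0 °C → rt; aq. Na2SO3; then 2 M HCl to pH 1, THF/H2O, rt
Reagents that add atoms: hydrogen peroxide, OO; water, O
Why: Alkaline peroxide oxidation of an arylboronic ester (aryl shift from boron to oxygen at the same carbon) gives phenol 10; aqueous acid then hydrolyses the dioxolane and the C2 hydroxyl captures C9 to close the six-membered hemiacetal, formed as a racemate and removed in step 5; the aryl triisopropylsilyl ether tolerates brief cold hydroxide and dilute acid.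

Step 5
Reactants: 11 8-methoxy-7-{[tri(propan-2-yl)silyl]oxy}-3,4-dihydro-2H-chromen-2-ol
Product: 12 8-methoxy-7-{[tri(propan-2-yl)silyl]oxy}-3,4-dihydro-2H-chromen-2-one
Conditions: pyridinium chlorochromate [C5H5NH][CrO3Cl] (1.5 equiv), NaOAc, 4 Å MS, CH2Cl2, rt
Reagents that add atoms: none
Why: Chlorochromate oxidation of a lactol to a lactone, well established for chroman-2-ols; the ring carries no free phenol at this stage, and the silyl and methyl ethers are inert to the buffered reagent.

Step 6
Reactants: 12 8-methoxy-7-{[tri(propan-2-yl)silyl]oxy}-3,4-dihydro-2H-chromen-2-one, 13 octadecan-1-ol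
Product: 16 octadecyl 3-(2-hydroxy-3-methoxy-4-{[tri(propan-2-yl)silyl]oxy}phenyl)propanoate, via sodium octadecan-1-olate 14 (not isolated), via ring-opened sodium phenolate 15 (not isolated)
Conditions: 13 (1.2 equiv), NaH (1.05 equiv), THF, 0 → 40 °C; then 12, 0 °C, 1 h; AcOH (1.2 equiv), 0 °C
Reagents that add atoms: none
Why: Alkoxide ring-opening (transesterification) of an aryl lactone; acyl substitution releases a phenoxide far less basic than the alkoxide, so one equivalent of alkoxide drives the opening to completion, and a cold acetic acid quench gives the hydroxy ester under conditions where re-closure is slow; attack at the hindered silicon is much slower than attack at the lactone carbonyl.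

Step 7
Reactants: 16 octadecyl 3-(2-hydroxy-3-methoxy-4-{[tri(propan-2-yl)silyl]oxy}phenyl)propanoate
Product: 17 octadecyl 3-(2,4-dihydroxy-3-methoxyphenyl)propanoate
Conditions: Bu4NF (1.1 equiv), AcOH (1.3 equiv), THF, 0 °C
Reagents that add atoms: none
Why: Fluoride cleavage of an aryl silyl ether; buffering with acetic acid keeps the medium near neutral so that the C2 phenoxide does not build up and attack the ester, and the ester and methyl ether are untouched.

## Compound list

1 | 4-chloro-2-methoxyphenol | COc1cc(Cl)ccc1O | starting material
2 | (4-chloro-2-methoxyphenoxy)tri(propan-2-yl)silane | COc1cc(Cl)ccc1O[Si](C(C)C)(C(C)C)C(C)C | intermediate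
3 | 2-(2-bromoethyl)-1,3-dioxolane | BrCCC1OCCO1 | starting material
4 | [2-(1,3-dioxolan-2-yl)ethyl]magnesium bromide | Br[Mg]CCC1OCCO1 | intermediate
5 | 2-isopropoxy-4,4,5,5-tetramethyl-1,3,2-dioxaborolane | CC(C)OB1OC(C)(C)C(C)(C)O1 | starting material
6 | {6-chloro-2-methoxy-3-[tri(propan-2-yl)silyloxy]phenyl}lithium (not isolated) | COc1c(O[Si](C(C)C)(C(C)C)C(C)C)ccc(Cl)c1[Li] | intermediate
7 | (2-methoxy-3,4-didehydrophenoxy)tri(propan-2-yl)silane (aryne; not isolated) | COC1=C(O[Si](C(C)C)(C(C)C)C(C)C)C=CC#C1 | intermediate
8 | {6-[2-(1,3-dioxolan-2-yl)ethyl]-2-methoxy-3-[tri(propan-2-yl)silyloxy]phenyl}magnesium bromide (not isolated) | COc1c(O[Si](C(C)C)(C(C)C)C(C)C)ccc(CCC2OCCO2)c1[Mg]Br | intermediate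
9 | {4-[2-(1,3-dioxolan-2-yl)ethyl]-2-methoxy-3-(4,4,5,5-tetramethyl-1,3,2-dioxaborolan-2-yl)phenoxy}tri(propan-2-yl)silane | COc1c(O[Si](C(C)C)(C(C)C)C(C)C)ccc(CCC2OCCO2)c1B1OC(C)(C)C(C)(C)O1 | intermediate
10 | 6-[2-(1,3-dioxolan-2-yl)ethyl]-2-methoxy-3-{[tri(propan-2-yl)silyl]oxy}phenol (not isolated) | COc1c(O[Si](C(C)C)(C(C)C)C(C)C)ccc(CCC2OCCO2)c1O | intermediate
11 | 8-methoxy-7-{[tri(propan-2-yl)silyl]oxy}-3,4-dihydro-2H-chromen-2-ol (racemic) | COc1c(O[Si](C(C)C)(C(C)C)C(C)C)ccc2CCC(O)Oc12 | intermediate
12 | 8-methoxy-7-{[tri(propan-2-yl)silyl]oxy}-3,4-dihydro-2H-chromen-2-one | COc1c(O[Si](C(C)C)(C(C)C)C(C)C)ccc2CCC(=O)Oc12 | intermediate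
13 | octadecan-1-ol | CCCCCCCCCCCCCCCCCCO | starting material
14 | sodium octadecan-1-olate (not isolated) | CCCCCCCCCCCCCCCCCC[O-].[Na+] | intermediate
15 | sodium 6-[3-(octadecyloxy)-3-oxopropyl]-2-methoxy-3-{[tri(propan-2-yl)silyl]oxy}phenolate (not isolated) | CCCCCCCCCCCCCCCCCCOC(=O)CCc1ccc(O[Si](C(C)C)(C(C)C)C(C)C)c(OC)c1[O-].[Na+] | intermediate
16 | octadecyl 3-(2-hydroxy-3-methoxy-4-{[tri(propan-2-yl)silyl]oxy}phenyl)propanoate | CCCCCCCCCCCCCCCCCCOC(=O)CCc1ccc(O[Si](C(C)C)(C(C)C)C(C)C)c(OC)c1O | intermediate
17 | octadecyl 3-(2,4-dihydroxy-3-methoxyphenyl)propanoate | CCCCCCCCCCCCCCCCCCOC(=O)CCc1ccc(O)c(OC)c1O | target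

## Step count and risk

Total steps: 7. Longest linear sequence: 6 steps (1 → 2 → 9 → 11 → 12 → 16 → 17, steps 1 and 3–7). The Grignard reagent 4 is a one-step branch (step 2).

**Step 3 (key step).** What may go wrong: aryne 7 may be captured by species other than the alkylmagnesium reagent. Addition of aryllithium 6 or arylmagnesium 8 would give biaryl coupling, and hydride transfer from the β-position of 4 would reduce the aryne. The regioselectivity of the addition may also erode if magnesium chelation by the methoxy oxygen guides the nucleophile to C2, and the acetal Grignard reagent may decompose if the elimination needs warming.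

Fallback, setting out from 2 and returning at 10: the two bonds are made in separate operations. The same lithiation of 2 is quenched with 5 at −78 °C, before the chloride is lost, to give {4-chloro-2-methoxy-3-(4,4,5,5-tetramethyl-1,3,2-dioxaborolan-2-yl)phenoxy}tri(propan-2-yl)silane F1. Alkaline hydrogen peroxide converts F1 into 6-chloro-2-methoxy-3-{[tri(propan-2-yl)silyl]oxy}phenol F2. The chain is then attached at the C–Cl bond of F2 by B-alkyl Suzuki–Miyaura coupling (Pd(OAc)2, 2-dicyclohexylphosphino-2',6'-dimethoxybiphenyl, K3PO4, THF/H2O, 65 °C) with 9-[2-(1,3-dioxolan-2-yl)ethyl]-9-borabicyclo[3.3.1]nonane F3, which is made by hydroboration of 2-ethenyl-1,3-dioxolane with 9-borabicyclo[3.3.1]nonane. The coupling gives 10, which enters the acid stage of step 4.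

**Step 4.** What may go wrong: protodeboronation of the hindered, electron-rich boronate may compete with oxidation. Once the phenol is free, the liberated aldehyde carbon may condense with the electron-rich ring under acid. The silyl ether may be partly lost.

Fallback, setting out from 9 and returning at 16: the ester is built while boron still masks the C2 oxygen, so neither lactol nor lactone is involved. Acetal exchange (pyridinium p-toluenesulfonate, acetone/H2O, 50 °C) gives 3-{3-methoxy-2-(4,4,5,5-tetramethyl-1,3,2-dioxaborolan-2-yl)-4-[tri(propan-2-yl)silyloxy]phenyl}propanal F4. Pinnick oxidation (NaClO2, NaH2PO4, 2-methylbut-2-ene, t-BuOH/H2O), in which the alkene scavenger protects the hindered boronate from hypochlorite, gives 3-{3-methoxy-2-(4,4,5,5-tetramethyl-1,3,2-dioxaborolan-2-yl)-4-[tri(propan-2-yl)silyloxy]phenyl}propanoic acid F5. Carbodiimide esterification of F5 with 13 (N-ethyl-N'-(3-dimethylaminopropyl)carbodiimide hydrochloride, 4-dimethylaminopyridine, CH2Cl2) gives octadecyl 3-{3-methoxy-2-(4,4,5,5-tetramethyl-1,3,2-dioxaborolan-2-yl)-4-[tri(propan-2-yl)silyloxy]phenyl}propanoate F6. Perborate oxidation (NaBO3·4H2O, THF/H2O, rt) of the C–B bond of F6 then gives 16.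

**Step 6.** What may go wrong: the alkoxide may attack silicon, the long-chain sodium alkoxide may be poorly soluble, and the hydroxy ester may re-close to the lactone with loss of 13 during work-up or chromatography.

Fallback, setting out from 12 and returning at 16: the ester C–O bond is made by alkylation at carbon instead of acyl substitution. Lactone 12 is saponified with LiOH (THF/H2O, 0 °C) and the solution is brought to pH 7–8 without further acidification. The carboxylate of 3-(2-hydroxy-3-methoxy-4-{[tri(propan-2-yl)silyl]oxy}phenyl)propanoic acid F7 is then alkylated with 1-bromooctadecane (KHCO3, DMF, 50 °C) to give 16. The weak base leaves the phenol protonated and unalkylated.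

**Step 7.** What may go wrong: phenoxide formed during desilylation may promote relactonisation with expulsion of 13, and the product diphenol may oxidise in air if the medium becomes basic.

Fallback, setting out from 12 and returning at 17: the order of the last two operations is reversed. Lactone 12 is desilylated first (Bu4NF/AcOH, THF, 0 °C) to 7-hydroxy-8-methoxy-3,4-dihydro-2H-chromen-2-one F8. F8 is opened with 2.1 equiv of 14 (one equivalent is consumed by the free phenol) under argon and quenched cold with acetic acid. The target 17 is then formed in the ring-opening and never meets fluoride.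

## Further compounds

F1 | step 3 | {4-chloro-2-methoxy-3-(4,4,5,5-tetramethyl-1,3,2-dioxaborolan-2-yl)phenoxy}tri(propan-2-yl)silane | COc1c(O[Si](C(C)C)(C(C)C)C(C)C)ccc(Cl)c1B1OC(C)(C)C(C)(C)O1
F2 | step 3 | 6-chloro-2-methoxy-3-{[tri(propan-2-yl)silyl]oxy}phenol | COc1c(O[Si](C(C)C)(C(C)C)C(C)C)ccc(Cl)c1O
F3 | step 3 | 9-[2-(1,3-dioxolan-2-yl)ethyl]-9-borabicyclo[3.3.1]nonane | O1CCOC1CCB1C2CCCC1CCC2
F4 | step 4 | 3-{3-methoxy-2-(4,4,5,5-tetramethyl-1,3,2-dioxaborolan-2-yl)-4-[tri(propan-2-yl)silyloxy]phenyl}propanal | COc1c(O[Si](C(C)C)(C(C)C)C(C)C)ccc(CCC=O)c1B1OC(C)(C)C(C)(C)O1
F5 | step 4 | 3-{3-methoxy-2-(4,4,5,5-tetramethyl-1,3,2-dioxaborolan-2-yl)-4-[tri(propan-2-yl)silyloxy]phenyl}propanoic acid | COc1c(O[Si](C(C)C)(C(C)C)C(C)C)ccc(CCC(=O)O)c1B1OC(C)(C)C(C)(C)O1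
F6 | step 4 | octadecyl 3-{3-methoxy-2-(4,4,5,5-tetramethyl-1,3,2-dioxaborolan-2-yl)-4-[tri(propan-2-yl)silyloxy]phenyl}propanoate | CCCCCCCCCCCCCCCCCCOC(=O)CCc1ccc(O[Si](C(C)C)(C(C)C)C(C)C)c(OC)c1B1OC(C)(C)C(C)(C)O1
F7 | step 6 | 3-(2-hydroxy-3-methoxy-4-{[tri(propan-2-yl)silyl]oxy}phenyl)propanoic acid | COc1c(O[Si](C(C)C)(C(C)C)C(C)C)ccc(CCC(=O)O)c1O
F8 | step 7 | 7-hydroxy-8-methoxy-3,4-dihydro-2H-chromen-2-one | COc1c(O)ccc2CCC(=O)Oc12
A1 | alternative 1 | dioctadecyl 4-(2-methoxyacetyl)heptanedioate | CCCCCCCCCCCCCCCCCCOC(=O)CCC(CCC(=O)OCCCCCCCCCCCCCCCCCC)C(=O)COC
A2 | alternative 1 | octadecyl 3-(3-methoxy-2,4-dioxocyclohexyl)propanoate (epimer and enol mixture) | CCCCCCCCCCCCCCCCCCOC(=O)CCC1CCC(=O)C(OC)C1=O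
A3 | alternative 2 | 1,3-bis(benzyloxy)-4-ethenyl-2-methoxybenzene | C=Cc1ccc(OCc2ccccc2)c(OC)c1OCc1ccccc1
A4 | alternative 2 | octadecyl 3-[2,4-bis(benzyloxy)-3-methoxyphenyl]propanoate | CCCCCCCCCCCCCCCCCCOC(=O)CCc1ccc(OCc2ccccc2)c(OC)c1OCc1ccccc1
A5 | alternative 3 | 4-[(dimethylamino)methyl]-2-methoxybenzene-1,3-diol | CN(C)Cc1ccc(O)c(OC)c1O
A6 | alternative 3 | 3-hydroxy-2-methoxy-6-methylidenecyclohexa-2,4-dien-1-one | C=C1C=CC(O)=C(OC)C1=O
A7 | alternative 3 | trimethyl{[1-(octadecyloxy)ethenyl]oxy}silane | C=C(OCCCCCCCCCCCCCCCCCC)O[Si](C)(C)C
A8 | alternative 3 | 8-methoxy-2-(octadecyloxy)-2-[(trimethylsilyl)oxy]-3,4-dihydro-2H-chromen-7-ol (racemic at the ortho ester carbon) | CCCCCCCCCCCCCCCCCCOC1(O[Si](C)(C)C)CCc2ccc(O)c(OC)c2O1
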